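All runs are calculated for substances that don't exist, and the scatter is random.

Treat the target in a late flask as a tank with a small inflow and a slow leak, and reckon just those two small terms.

| flask | substrate | gas phase | remark | time |
|---|---|---|---|---|
| zeta | 20 mM | 2.5 mM (held) | the very flask that is asked about, followed so far |  |
| epsilon | 13 mM | 2.5 mM (held) | run made earlier |  |
| flask | 20 mM | 2.5 mM (held) |  | 5.0 h |

- zeta (time / min: target / %, substrate / %): 3.00: 0, 97.2; 8.00: 2.3, 91.8; 15.0: 6.8, 85.2; 25.0: 8.3, 74.5; 30.0: 11.1, 71.3; 40.0: 14.0, 61.1; 50.0: 15.9, 52.5
- epsilon (time / h: target / %, substrate / %): 0.250: 6.6, 84.0; 0.417: 9.0, 74.4; 0.667: 15.1, 61.3; 1.00: 19.8, 46.6; 1.50: 25.2, 32.4; 2.50: 27.9, 13.6; 4.00: 27.8, 4.7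

(readings scatter by 1 percentage point)

- the analysis behind the earlier runs scatters by 1 percentage point, standard deviation
- at the start none of the gas phase is in solution

- ochre: doubling the saturation concentration of gas phase, all else as stated
- grey: doubling the transfer coefficient of the gas phase, all else as stated

- target at 5.0 h, in percent of the substrate charged
- the change that raises the amount of target at 5.0 h, in percent of the substrate charged most ("none" if none brings more than 2 percentage points) (ochre / grey / none)
- amount of target at 5.0 h, in percent of the substrate charged, after grey

What is the large term? Epsilon's last reading, c(target) = 27.8% of the charge at 4.00 h, which stands 1.00 h before the asked time.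

What is the inflow? In epsilon at 0.667 h, target is 39.0% of the substrate consumed, which I take as the selectivity, a reading with the readings' scatter. Epsilon's substrate falls at 0.708 h⁻¹ between its last readings, so I reckon that the remaining time adds 0.93 percentage points.

And the leak? From 2.50 h to 4.00 h, epsilon consumed substrate worth 3.5 points of target, yet target changed by −0.1 points. Dividing the difference by the mean target and the interval gives the loss constant 0.0855 h⁻¹, the fraction of target lost per hour, a reading with the readings' scatter. I reckon that it takes 2.4 points, less than the large term.

But epsilon was charged at 13 mM, the flask at 20 mM? At 40.0 min, zeta and epsilon differ in target by 1.1 points, against a scatter of 1 point, so I make no correction for charge.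

My figure for the flask is 26.4%. The forecast gives 24% (21% to 27%), names ochre and puts grey at 26.5% (23.5% to 30%). It lowers its figure for charge, “so 20 mM gives about 24%”, and mine does not.

    gas phase ⇌ dissolved gas, rate k1*(csat - [dissolved gas]) (kL = 0.430 min⁻¹)
    substrate + dissolved gas → target (k = 2.10 M⁻¹ min⁻¹)
    substrate → side product (k = 0.00760 min⁻¹)
    target → over-reaction product (k = 0.00180 min⁻¹)
    substrate → decomposition product (k = 2.40 × 10⁻⁶ min⁻¹)

The flask gives 25.7%. The best change is ochre, gaining 11 points against 0.49 points for grey, and grey gives 26.2%. One change that would take the flask out of the forecast's range is a later asked time: at 10.0 h this flask holds 15.5%, less than the forecast's low end. The loss constant, applied to 25.7%, reckons 16.7% for that time. For the neighbour flask left until 20 h it reckons 7.11%, and that flask holds 5.29%.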